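(The readings are calculated with made-up constants, noise included.)

Set larch beside beta before reading anything off beta's last readings: the two flasks share their electrophile, nucleophile and free base, and differ in protic impurity and time.

the same everywhere: electrophile 0.80 M
- beta: nucleophile 0.84 M; free base 0.40 M; protic impurity 0.24 M; run made earlier
- alder: nucleophile 0.840 M; free base 0.600 M; protic impurity 0.160 M; time 3.0 min
- larch: nucleophile 0.840 M; free base 0.400 M; protic impurity 0.160 M; time 3.0 min

beta run (percent of the electrophile charged)

| time / s | electrophile / % | target / % |
|---|---|---|
| 10.0 | 74 | 8 |
| 12.0 | 71 | 14 |
| 20.0 | 59 | 18 |
| 40.0 | 51 | 21 |

(readings scatter by 2 percentage points)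

- what was read earlier has a scatter of 2 percentage points, one standard deviation
- no earlier run changes the charge of free base; that part of a forecast is a guess
- no earlier run changes the charge of protic impurity; that part of a forecast is a guess

* part of the electrophile that has reacted at the end, alder
* part of the electrophile that has reacted at the end, larch
* what raising the concentration of free base from its lowest to its highest value here does to the part of the electrophile that has reacted (changes below 5 percentage points count as none) (no change / it rises / it falls)

By 40.0 s, beta has lost 28.0% of its electrophile to something other than target, as a reading. That is close to beta's charged [protic impurity] over charged [electrophile], 30.0%. I call this ratio the toll, the part of the electrophile spent on protic impurity at one to one; it is 20.0% for larch, less than beta's, so larch should lose less that way.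

Adding beta's target at that reading, 21%, I start larch from 41.0%. Holding the target's last slope up to 3.0 min gives 62.0%, and I commit to that span. Beta's target at 40.0 s amounts to 0.168 M, less than its 0.40 M of free base. So even if each target used up one free base, beta's free base has not run out at that reading, and I guess that alder, with more of it, ends level with larch. It stays a guess, since no earlier run varies free base.

The forecast gives 74% for alder (62% to 81%), 50% for larch (44% to 57%) and "it rises", on the ground “so the base caps conversion”. There it parts from my reckoning.

    electrophile + nucleophile → acid set free + target (k = 0.0192 /M/s)
    nucleophile + acid set free ⇌ protonated nucleophile, settled at all times (K = 10800 /M)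
    acid set free + free base ⇌ salt of the base, settled at all times (K = 3.70 /M)
    nucleophile ⇌ dormant form (K = 5.50, k = 0.0204 /s)
    electrophile + protic impurity → quenched substrate (k = 0.0983 /M/s)

The flask gives 51.8% for alder and 51.8% for larch, so the trend is "no change", a change of 0.013 percentage points, and alder lies below the forecast's low end. Alder holds 20.0% of quenched substrate at the asked time, against a toll of 20.0%, with protic impurity, the limiting reagent of quenching, down to 0.0365% of its charge. The half-life of alder's electrophile by quenching grows from 1.6 min at 0.195 min to 34 h at the asked time, long against the 3.0 min of the run. A neighbour of alder with 0.040 M of protic impurity has a toll of 5.00% and ends with 5.00% of quenched substrate.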